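The ten-membered ring (germacrane numbering: C4 tertiary carbinol, C5 methylene, C6 ester carbinol, C7=C8–C9=C10 diene) is opened at C5–C6. Because the oxygens on C4 and C6 are 1,3-related, a C4=C5 double bond can be written in, which turns C6 into a bis-allylic carbinol. The key step, an asymmetric Nozaki–Hiyama–Kishi macrocyclisation of an acyclic (2Z,4E)-dienal that ends in an (E)-alkenyl iodide, closes the ring, forms C5–C6 and sets C6 in one operation. The C6 hydroxyl then steers oxygen to C4, and C4 later resets C6. The precursor stems from a symmetrical bis(alkenyl iodide), one end serving the Stille coupling, the other the ring closure.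

Key step: step 5

Assumption: the (S)-configured oxazoline–sulfonamide ligand is taken to give the (S)-carbinol 10. If the sense of induction is the opposite, its enantiomer is used and nothing else changes.

Step 1
Reactants: 1 hepta-1,6-diyne
Product: 3 (1E,6E)-1,7-diiodo-2,6-dimethylhepta-1,6-diene, via bis(dimethylalanyl)diene 2 (not isolated)
Conditions: Me3Al (5 equiv), Cp2ZrCl2 (0.4 equiv), CH2Cl2, 0 °C to rt; then I2, THF, −30 °C
Reagents that add atoms: trimethylaluminium C[Al](C)C; iodine II
Why: Zirconium-catalysed Negishi carboalumination adds methyl and aluminium syn across each terminal alkyne with aluminium at the terminus, and iodinolysis with retention should give both (E)-2-methylalkenyl iodides at once.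

Step 2
Reactants: 4 prop-2-yn-1-ol
Product: 6 (2Z)-2-(propan-2-yl)-3-(tributylstannyl)prop-2-en-1-ol, via oxamagnesole chelate 5 (not isolated)
Conditions: iPrMgCl (3 equiv), CuI (10 mol%), THF, −10 °C to rt; then Bu3SnCl, 0 °C to rt
Reagents that add atoms: isopropylmagnesium chloride CC(C)[Mg]Cl; tributyltin chloride CCCC[Sn](Cl)(CCCC)CCCC
Why: Copper-catalysed anti-carbomagnesiation of the propargylic alkoxide places isopropyl on C2 and magnesium on C3 within a five-membered chelate, so that stannylation with retention fixes tin cis to the hydroxymethyl group, which later becomes the Z geometry of C7=C8.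

Step 3
Reactants: 3 (1E,6E)-1,7-diiodo-2,6-dimethylhepta-1,6-diene (3 equiv); 6 (2Z)-2-(propan-2-yl)-3-(tributylstannyl)prop-2-en-1-ol
Product: 7 (2Z,4E,9E)-10-iodo-5,9-dimethyl-2-(propan-2-yl)deca-2,4,9-trien-1-ol
Conditions: Pd2(dba)3 (2.5 mol%), AsPh3 (10 mol%), NMP, rt
Reagents that add atoms: none
Why: Stille coupling proceeds with retention at both alkenyl partners, and the excess of the symmetrical diiodide 3 should hold the reaction at monocoupling, the surplus being recovered.

Step 4
Reactants: 7 (2Z,4E,9E)-10-iodo-5,9-dimethyl-2-(propan-2-yl)deca-2,4,9-trien-1-ol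
Product: 8 (2Z,4E,9E)-10-iodo-5,9-dimethyl-2-(propan-2-yl)deca-2,4,9-trienal
Conditions: activated MnO2, CH2Cl2, 0 °C, short contact; cold filtration, solution used at once
Reagents that add atoms: none
Why: Activated MnO2 oxidises the dienylic alcohol selectively under neutral conditions, which should preserve the labile 2Z geometry as long as the aldehyde is kept cold and used at once.

Step 5
Reactants: 8 (2Z,4E,9E)-10-iodo-5,9-dimethyl-2-(propan-2-yl)deca-2,4,9-trienal
Product: 10 (1S,2Z,4E,9E)-5,9-dimethyl-2-(propan-2-yl)cyclodeca-2,4,9-trien-1-ol, via alkenylchromium species 9 (not isolated)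
Conditions: CrCl2 (6 equiv), N-[2-((4S)-4-isopropyl-4,5-dihydrooxazol-2-yl)-6-methylphenyl]methanesulfonamide (6.6 equiv), Et3N (6.6 equiv), NiCl2 (cat.), THF, rt; slow addition of cold 8 to a final 1 mM; aq. sodium serinate work-up
Reagents that add atoms: none
Why: Zerovalent nickel inserts into the C–I bond of 8 with retention, the alkenyl group passes to trivalent chromium (9) and adds irreversibly to the aldehyde carbon, so that the C5–C6 bond and the ten-membered carbocycle arise together. The closest known reaction type is the Nozaki–Hiyama–Kishi macrocyclisation of alkenyl iodide aldehydes, including its asymmetric form with chromium oxazoline–sulfonamide complexes. The ring closes in the 10-exo-trig mode. The only new stereocentre, C6, is controlled by the chiral sulfonamide on chromium, which binds the aldehyde and leaves one face open to the alkenyl ligand to give the S carbinol, while the E geometry of C4=C5 is carried over from the configurationally stable alkenylchromium. The step needs pure 1,2-addition, since attack at the δ-carbon C10 would close a six-membered ring, and this is secured by the strict carbonyl selectivity of alkenylchromium reagents, which also ignore the diene. Ring closure over oligomerisation is secured by slow addition at high dilution and by the 2Z geometry of 8, which turns the formyl group back toward the chain, and the short life of 8 in the flask limits scrambling of C9=C10 through its 2H-pyran valence isomer.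

Step 6
Reactants: 10 (1S,2Z,4E,9E)-5,9-dimethyl-2-(propan-2-yl)cyclodeca-2,4,9-trien-1-ol
Product: 11 (1S,2R,3Z,5E,10S)-6,10-dimethyl-3-(propan-2-yl)-11-oxabicyclo[8.1.0]undeca-3,5-dien-2-ol
Conditions: VO(acac)2 (5 mol%), t-BuOOH (1.2 equiv, decane), CH2Cl2, 0 °C
Reagents that add atoms: tert-butyl hydroperoxide CC(C)(C)OO
Why: Hydroxyl-directed vanadium-catalysed epoxidation delivers oxygen from the C6 alkoxide to the outer face of the strained E C4=C5 bond in the conformer that holds C6–H in the alkene plane next to the C4 methyl group (minimal allylic 1,3-strain), which sets C4 as S, while the conjugated, isopropyl-shielded C7=C8 bond is the less nucleophilic one.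

Step 7
Reactants: 11 (1S,2R,3Z,5E,10S)-6,10-dimethyl-3-(propan-2-yl)-11-oxabicyclo[8.1.0]undeca-3,5-dien-2-ol
Product: 12 (1R,3Z,5E,10S)-6,10-dimethyl-3-(propan-2-yl)-11-oxabicyclo[8.1.0]undeca-3,5-dien-2-one
Conditions: Dess–Martin periodinane, CH2Cl2, 0 °C to rt
Reagents that add atoms: none
Why: Dess–Martin oxidation converts the secondary alcohol into the ketone under mild conditions that leave epoxide and diene untouched, giving up the C6 centre only after it has passed its information on to C4.

Step 8
Reactants: 12 (1R,3Z,5E,10S)-6,10-dimethyl-3-(propan-2-yl)-11-oxabicyclo[8.1.0]undeca-3,5-dien-2-one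
Product: 13 (2Z,4E,9S)-9-hydroxy-5,9-dimethyl-2-(propan-2-yl)cyclodeca-2,4-dien-1-one
Conditions: SmI2 (2.5 equiv), THF/MeOH, −90 °C
Reagents that add atoms: none
Why: Single-electron reduction of the α,β-epoxy ketone by SmI2 cleaves the Cα–O bond through the ketyl and the samarium enolate, so that no backside attack from inside the ring is needed and the tertiary C4–O bond keeps its configuration.

Step 9
Reactants: 13 (2Z,4E,9S)-9-hydroxy-5,9-dimethyl-2-(propan-2-yl)cyclodeca-2,4-dien-1-one
Product: 15 (1S,3S,4Z,6E)-1,7-dimethyl-4-(propan-2-yl)cyclodeca-4,6-diene-1,3-diol, via diethylboron chelate 14 (not isolated)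
Conditions: Et2BOMe, THF/MeOH (4:1), −78 °C; NaBH4, −78 °C; AcOH quench, co-evaporation from MeOH
Reagents that add atoms: none
Why: In this Narasaka–Prasad reduction the boron chelate 14 holds both ring bonds equatorial in a six-membered half-chair and external hydride attacks the carbonyl axially in a 1,2-sense, which should give the 1,3-syn diol and so reset C6 as S under the control of C4.

Step 10
Reactants: 15 (1S,3S,4Z,6E)-1,7-dimethyl-4-(propan-2-yl)cyclodeca-4,6-diene-1,3-diol; 16 4-acetoxybenzoyl chloride
Product: 17 (1S,2Z,4E,9S)-9-hydroxy-5,9-dimethyl-2-(propan-2-yl)cyclodeca-2,4-dien-1-yl 4-acetoxybenzoate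
Conditions: 16 (1.2 equiv), pyridine, DMAP (cat.), CH2Cl2, 0 °C to rt
Reagents that add atoms: none
Why: DMAP-catalysed acylation distinguishes the secondary C6 hydroxyl from the hindered tertiary C4 hydroxyl and does not touch either stereocentre.

Step 11
Reactants: 17 (1S,2Z,4E,9S)-9-hydroxy-5,9-dimethyl-2-(propan-2-yl)cyclodeca-2,4-dien-1-yl 4-acetoxybenzoate
Product: 18 (1S,2Z,4E,9S)-9-hydroxy-5,9-dimethyl-2-(propan-2-yl)cyclodeca-2,4-dien-1-yl 4-hydroxybenzoate (CNP0130127.1)
Conditions: K2CO3 (cat.), MeOH, 0 °C
Reagents that add atoms: none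
Why: Base-catalysed methanolysis cleaves the activated aryl acetate much faster than the hindered secondary benzoate, whose reactivity falls further once the phenoxide has formed.

Compound list
1 | hepta-1,6-diyne | C#CCCCC#C | starting material
2 | (1E,6E)-1,7-bis(dimethylalanyl)-2,6-dimethylhepta-1,6-diene | C[Al](C)/C=C(\C)CCC/C(C)=C/[Al](C)C | intermediate
3 | (1E,6E)-1,7-diiodo-2,6-dimethylhepta-1,6-diene | I/C=C(\C)CCC/C(C)=C/I | intermediate
4 | prop-2-yn-1-ol | C#CCO | starting material
5 | 4-(propan-2-yl)-2,5-dihydro-1,2-oxamagnesole (chelated alkenylmagnesium alkoxide) | CC(C)C1=C[Mg]OC1 | intermediate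
6 | (2Z)-2-(propan-2-yl)-3-(tributylstannyl)prop-2-en-1-ol | CCCC[Sn](CCCC)(CCCC)/C=C(\CO)C(C)C | intermediate
7 | (2Z,4E,9E)-10-iodo-5,9-dimethyl-2-(propan-2-yl)deca-2,4,9-trien-1-ol | C/C(CCC/C(C)=C/I)=C\C=C(\C(C)C)CO | intermediate
8 | (2Z,4E,9E)-10-iodo-5,9-dimethyl-2-(propan-2-yl)deca-2,4,9-trienal | C/C(CCC/C(C)=C/I)=C\C=C(\C(C)C)C=O | intermediate
9 | alkenylchromium species from 8 (chromium drawn as its dichloride, sulfonamide ligand and solvent omitted) | C/C(CCC/C(C)=C/[Cr](Cl)Cl)=C\C=C(\C(C)C)C=O | intermediate
10 | (1S,2Z,4E,9E)-5,9-dimethyl-2-(propan-2-yl)cyclodeca-2,4,9-trien-1-ol | C/C1=C\C=C(\C(C)C)[C@@H](O)/C=C(\C)CCC1 | intermediate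
11 | (1S,2R,3Z,5E,10S)-6,10-dimethyl-3-(propan-2-yl)-11-oxabicyclo[8.1.0]undeca-3,5-dien-2-ol | C/C1=C\C=C(\C(C)C)[C@@H](O)[C@@H]2O[C@@]2(C)CCC1 | intermediate
12 | (1R,3Z,5E,10S)-6,10-dimethyl-3-(propan-2-yl)-11-oxabicyclo[8.1.0]undeca-3,5-dien-2-one | C/C1=C\C=C(\C(C)C)C(=O)[C@@H]2O[C@@]2(C)CCC1 | intermediate
13 | (2Z,4E,9S)-9-hydroxy-5,9-dimethyl-2-(propan-2-yl)cyclodeca-2,4-dien-1-one | C/C1=C\C=C(\C(C)C)C(=O)C[C@@](C)(O)CCC1 | intermediate
14 | diethylborinate (boron chelate) of 13 | C/C1=C\C=C(\C(C)C)C(=O)C[C@@](C)(OB(CC)CC)CCC1 | intermediate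
15 | (1S,3S,4Z,6E)-1,7-dimethyl-4-(propan-2-yl)cyclodeca-4,6-diene-1,3-diol | C/C1=C\C=C(\C(C)C)[C@@H](O)C[C@@](C)(O)CCC1 | intermediate
16 | 4-acetoxybenzoyl chloride | CC(=O)Oc1ccc(cc1)C(Cl)=O | starting material
17 | (1S,2Z,4E,9S)-9-hydroxy-5,9-dimethyl-2-(propan-2-yl)cyclodeca-2,4-dien-1-yl 4-acetoxybenzoate | C/C1=C\C=C(\C(C)C)[C@@H](OC(=O)c2ccc(OC(C)=O)cc2)C[C@@](C)(O)CCC1 | intermediate
18 | (1S,2Z,4E,9S)-9-hydroxy-5,9-dimethyl-2-(propan-2-yl)cyclodeca-2,4-dien-1-yl 4-hydroxybenzoate (CNP0130127.1) | C/C1=C\C=C(\C(C)C)[C@@H](OC(=O)c2ccc(O)cc2)C[C@@](C)(O)CCC1 | target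

Total step count: 11
Longest linear sequence: 10 (steps 1 and 3 to 11)

Steps most likely to fail

1. Step 5 (ring closure). The chiral chromium complex may discriminate the two aldehyde faces poorly, above all at the high dilution that the strained ring demands. That would lower the enantiomeric purity of everything that follows. Fallback: the centre is set by reduction instead of addition. Setting out from 8, the closure is run with CrCl2 and catalytic NiCl2 without ligand to give the racemic trienol F1. Dess–Martin oxidation then gives the achiral cross-conjugated dienone F2. Corey–Bakshi–Shibata reduction with the (R)-methyl-oxazaborolidine and catecholborane should tell the α-branched dienyl arm from the slimmer alkenyl arm, and it comes back to the route at 10.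

2. Step 6 (epoxidation). Oxygen transfer to the C7=C8 bond, which is also allylic to the C6 hydroxyl, may compete. Oxidation of the bis-allylic alcohol to the ketone may erode chemoselectivity as well. Fallback: oxygen is brought to C4 through a nucleophilic boron unit instead of an electrophilic oxygen. Setting out from 10, Dess–Martin oxidation gives the dienone F2 of the first fallback. Copper-catalysed enantioselective conjugate borylation (CuCl, NaOtBu, the enantiomer of Josiphos that delivers (R)-F3, B2pin2, MeOH) of the strained β,β-disubstituted C4=C5 enone arm gives the tertiary β-boryl ketone F3. Oxidation with NaBO3 proceeds with retention and comes back to the route at 13, so steps 6 to 8 are bypassed.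

3. Step 4 (oxidation to the dienal). Thermal equilibration of 8 with its 2H-pyran valence isomer (oxa-6π electrocyclisation and reopening) may scramble the C9=C10 geometry. Prolonged contact with the oxidant may isomerise the 2Z bond. Fallback: the aldehyde is made before the diene. Setting out from 6, MnO2 gives the stannyl enal F4, which has no diene and cannot electrocyclise. Its Stille coupling with 3 then becomes the last operation before ring closure and comes back to the route at 8, whose cold filtered solution is fed directly to the chromium reagent.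

Further compounds
F1 | step 5 | racemic (2Z,4E,9E)-5,9-dimethyl-2-(propan-2-yl)cyclodeca-2,4,9-trien-1-ol | C/C1=C\C=C(\C(C)C)C(O)/C=C(\C)CCC1
F2 | step 5 | (2Z,4E,9E)-5,9-dimethyl-2-(propan-2-yl)cyclodeca-2,4,9-trien-1-one | C/C1=C\C=C(\C(C)C)C(=O)/C=C(\C)CCC1
F3 | step 6 | (2Z,4E)-5,9-dimethyl-2-(propan-2-yl)-9-(4,4,5,5-tetramethyl-1,3,2-dioxaborolan-2-yl)cyclodeca-2,4-dien-1-one, boron in the place of the C4 hydroxyl of 13 | C/C1=C\C=C(\C(C)C)C(=O)C[C@@](C)(B2OC(C)(C)C(C)(C)O2)CCC1
F4 | step 4 | (2Z)-2-(propan-2-yl)-3-(tributylstannyl)prop-2-enal | CCCC[Sn](CCCC)(CCCC)/C=C(\C=O)C(C)C
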